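Assumption: the side chain is numbered C1′ (benzylic CH2) to C15′ (tertiary carbinol carbon); compounds 4 and 11 are bought as single enantiomers.

**Retrosynthetic overview**
1. C1′–C2′: photochemical o-quinone-methide alkenylation joins the bought phenol (as its salicyl alcohol) to an (E)-alkenylboronic acid that carries C2′–C12′.
2. C3′–C4′: acetylide opening of a bought (R)-glycidic ester, which supplies C5′; its ester carbon becomes C6′ through a 1,1-dibromoalkene.
3. C7′–C8′, then C7′–CH3: trans-selective B-alkyl Suzuki coupling and Negishi methylation on that dibromoalkene; the alkyl partner comes from the bought (R)-Roche ester, which supplies C11′.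
4. C2′–B/C3′–CH3: Cu-catalysed methylboration of the terminal alkyne. C12′–C13′: Weinreb amide plus a vinyllithium from bought 2-methylbut-3-yn-2-ol, then desilylation.
5. No ring is formed at any stage; the only ring, the arene, is bought.

**Route**

Step 1
Reactants: 1 4-methoxy-2-methylphenol
Product: 3 2-(hydroxymethyl)-4-methoxy-6-methylphenol, via sodium phenolate 2 (not isolated)
Conditions: NaOH (1.0 equiv), 37% aq. CH2O (1.5 equiv), H2O, 20 °C, 24 h; then 1 M HCl to pH 6
Reagents that add atoms: formaldehyde, C=O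
Why: Lederer–Manasse hydroxymethylation, in which the phenolate attacks formaldehyde at its only free ortho position (para carries OMe, the other ortho carries CH3); no stereocentre is involved.

Step 2
Reactants: 4 methyl (2R)-oxirane-2-carboxylate (methyl (R)-glycidate); 5 ethynyltrimethylsilane
Product: 7 methyl (2R)-2-hydroxy-5-(trimethylsilyl)pent-4-ynoate, via lithium acetylide 6 (not isolated)
Conditions: 5, n-BuLi, THF, −78 °C; BF3·OEt2; then 4, −78 °C; aq. NH4Cl
Reagents that add atoms: none
Why: Yamaguchi–Hirao BF3-promoted alkynylation opens the epoxide at its unsubstituted CH2 at −78 °C, so the ester and the bought C–O stereocentre (future C5′, R) are not touched.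

Step 3
Reactants: 7 methyl (2R)-2-hydroxy-5-(trimethylsilyl)pent-4-ynoate
Product: 8 methyl (2R)-2-[(tert-butyldimethylsilyl)oxy]-5-(trimethylsilyl)pent-4-ynoate
Conditions: TBSCl, imidazole, DMF, 20 °C
Reagents that add atoms: tert-butyldimethylsilyl chloride, CC(C)(C)[Si](C)(C)Cl
Why: Standard imidazole-mediated O-silylation of the secondary alcohol; the stereocentre is untouched and the ether survives every later step until the final fluoride treatment.

Step 4
Reactants: 8 methyl (2R)-2-[(tert-butyldimethylsilyl)oxy]-5-(trimethylsilyl)pent-4-ynoate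
Product: 9 (2R)-2-[(tert-butyldimethylsilyl)oxy]-5-(trimethylsilyl)pent-4-ynal
Conditions: (i-Bu)2AlH (1.1 equiv), CH2Cl2, −78 °C; aq. potassium sodium tartrate
Reagents that add atoms: none
Why: Half-reduction of an α-silyloxy ester with (i-Bu)2AlH stops at the chelated tetrahedral aluminate at −78 °C and releases the aldehyde on work-up without α-epimerisation.

Step 5
Reactants: 9 (2R)-2-[(tert-butyldimethylsilyl)oxy]-5-(trimethylsilyl)pent-4-ynal
Product: 10 tert-butyl{[(3R)-1,1-dibromo-6-(trimethylsilyl)hex-1-en-5-yn-3-yl]oxy}dimethylsilane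
Conditions: CBr4, PPh3, Zn, CH2Cl2, 0 °C
Reagents that add atoms: carbon tetrabromide, BrC(Br)(Br)Br
Why: Ramirez dibromo-olefination (first stage of the Corey–Fuchs sequence) is a near-neutral Wittig reaction that does not epimerise the α-silyloxy aldehyde.

Step 6
Reactants: 11 methyl (2R)-3-hydroxy-2-methylpropanoate ((R)-Roche ester)
Product: 12 methyl (2S)-3-iodo-2-methylpropanoate
Conditions: I2, PPh3, imidazole, CH2Cl2, 0 → 20 °C
Reagents that add atoms: iodine, II
Why: Appel-type (Garegg–Samuelsson) iodination of the primary alcohol leaves the bought methyl stereocentre (future C11′) untouched; the descriptor changes from R to S only through CIP priorities.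

Step 7
Reactants: 12 methyl (2S)-3-iodo-2-methylpropanoate; 13 bromoethene
Product: 15 methyl (2R)-2-methylpent-4-enoate, via alkylzinc iodide 14 (not isolated)
Conditions: Zn dust (TMSCl-activated), DMF, 20 °C; then 13 (1 M in THF), Pd2(dba)3 (2 mol%), P(o-tol)3 (8 mol%), 20 °C
Reagents that add atoms: none
Why: Zinc insertion gives the ester-chelated alkylzinc whose stereocentre is β to zinc and not involved, and Negishi coupling with the vinyl bromide forms C8′–C9′/C10′ connectivity without racemisation.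

Step 8
Reactants: 15 methyl (2R)-2-methylpent-4-enoate
Product: 16 (2R)-N-methoxy-N,2-dimethylpent-4-enamide
Conditions: MeNHOMe·HCl, i-PrMgCl, THF, −20 °C
Reagents that add atoms: N,O-dimethylhydroxylamine hydrochloride, CNOC.Cl
Why: Weinreb amidation by the pre-formed magnesium amide at −20 °C is faster than ester enolisation, so the α-methyl stereocentre is retained.

Step 9
Reactants: 16 (2R)-N-methoxy-N,2-dimethylpent-4-enamide; 10 tert-butyl{[(3R)-1,1-dibromo-6-(trimethylsilyl)hex-1-en-5-yn-3-yl]oxy}dimethylsilane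
Product: 18 (2R,6Z,8R)-6-bromo-8-[(tert-butyldimethylsilyl)oxy]-N-methoxy-N,2-dimethyl-11-(trimethylsilyl)undec-6-en-10-ynamide, via alkylborane 17 (not isolated)
Conditions: 16, 9-BBN, THF, 0 → 20 °C; then 10, PdCl2(dppf) (5 mol%), AsPh3, aq. K3PO4, THF/DMF, 20 °C
Reagents that add atoms: none
Why: Anti-Markovnikov hydroboration followed by B-alkyl Suzuki–Miyaura coupling, in which zerovalent palladium inserts selectively into the less hindered C–Br bond trans to the CH(OTBS) group, places the chain (C8′) trans to C5′ and keeps the cis bromide.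

Step 10
Reactants: 18 (2R,6Z,8R)-6-bromo-8-[(tert-butyldimethylsilyl)oxy]-N-methoxy-N,2-dimethyl-11-(trimethylsilyl)undec-6-en-10-ynamide
Product: 20 (2R,6E,8R)-8-[(tert-butyldimethylsilyl)oxy]-N-methoxy-N,2,6-trimethylundec-6-en-10-ynamide, via silylalkyne 19 (not isolated)
Conditions: Me2Zn, Pd(P(t-Bu)3)2 (3 mol%), THF, 0 → 20 °C; then MeOH, K2CO3, 20 °C
Reagents that add atoms: dimethylzinc, C[Zn]C
Why: Negishi methylation of the alkenyl bromide proceeds with retention to give the E-trisubstituted C6′=C7′ alkene, and K2CO3/MeOH then removes only the alkynyl silyl group (TBS ether and Weinreb amide are stable).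

Step 11
Reactants: 20 (2R,6E,8R)-8-[(tert-butyldimethylsilyl)oxy]-N-methoxy-N,2,6-trimethylundec-6-en-10-ynamide
Product: 22 [(1E,4R,5E,10R)-4-[(tert-butyldimethylsilyl)oxy]-11-[methoxy(methyl)amino]-2,6,10-trimethyl-11-oxoundeca-1,5-dien-1-yl]boronic acid, via pinacol boronate 21 (not isolated)
Conditions: CuCl (10 mol%), Xantphos (10 mol%), NaOtBu, B2pin2, MeI, THF, 20 °C; then NaIO4, NH4OAc, H2O, 20 °C
Reagents that add atoms: bis(pinacolato)diboron, CC1(C)OB(OC1(C)C)B1OC(C)(C)C(C)(C)O1; iodomethane, CI; water, O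
Why: Copper-catalysed formal methylboration (syn borylcupration with boron on the terminal carbon, then methylation of the alkenylcopper with retention) sets the E-C2′=C3′ alkene, and periodate cleavage of pinacol frees the boronic acid.

Step 12
Reactants: 22 [(1E,4R,5E,10R)-4-[(tert-butyldimethylsilyl)oxy]-11-[methoxy(methyl)amino]-2,6,10-trimethyl-11-oxoundeca-1,5-dien-1-yl]boronic acid; 3 2-(hydroxymethyl)-4-methoxy-6-methylphenol
Product: 24 (2R,6E,8R,10E)-8-[(tert-butyldimethylsilyl)oxy]-12-(2-hydroxy-5-methoxy-3-methylphenyl)-N-methoxy-N,2,6,10-tetramethyldodeca-6,10-dienamide, via quinone methide 23 (not isolated)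
Conditions: 3 (3 equiv), hν (300 nm), degassed MeCN/H2O 4:1, 15 °C, FEP flow coil
Reagents that add atoms: none
Why: Proposed new method: 300 nm excitation of the salicyl alcohol causes excited-state proton transfer and loss of water to the o-quinone methide 23 (known photodehydration); the boronic acid, pre-associated through its labile cyclic salicyl boronate, binds the quinone-methide oxygen as a boron ate complex and delivers the alkenyl group to the exocyclic CH2 through a six-membered transition state with retention of E geometry, rearomatisation being the driving force and rehydration merely returning 3; the closest known reactions are the thermal biphenol-catalysed (Petasis-type) addition of alkenylboronates to aryl-substituted o-quinone methides and the trapping of photogenerated o-quinone methides by heteroatom nucleophiles and vinyl ethers; no stereocentre is formed or touched.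

Step 13
Reactants: 25 2-methylbut-3-yn-2-ol
Product: 26 (3E)-2-methyl-4-(tributylstannyl)but-3-en-2-ol
Conditions: Bu3SnH, PdCl2(PPh3)2 (2 mol%), THF, 0 → 20 °C
Reagents that add atoms: tributylstannane, CCCC[SnH](CCCC)CCCC
Why: Palladium-catalysed syn-hydrostannation places tin on the terminal carbon, away from the bulky tertiary carbinol, and gives the E-vinylstannane.

Step 14
Reactants: 24 (2R,6E,8R,10E)-8-[(tert-butyldimethylsilyl)oxy]-12-(2-hydroxy-5-methoxy-3-methylphenyl)-N-methoxy-N,2,6,10-tetramethyldodeca-6,10-dienamide; 26 (3E)-2-methyl-4-(tributylstannyl)but-3-en-2-ol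
Product: 29 (3E,6R,10E,12R,14E)-12-[(tert-butyldimethylsilyl)oxy]-2-hydroxy-16-(2-hydroxy-5-methoxy-3-methylphenyl)-2,6,10,14-tetramethylhexadeca-3,10,14-trien-5-one, via lithium phenoxide 27 (not isolated), via dilithio reagent 28 (not isolated)
Conditions: 26 (3 equiv), n-BuLi (6 equiv), THF, −78 → −40 °C; 24, LiN(SiMe3)2 (1.05 equiv), THF, −78 °C; combine, −78 → −30 °C; aq. NH4Cl
Reagents that add atoms: none
Why: Tin–lithium exchange gives the E-vinyllithium with retention, and Weinreb ketone synthesis through the stable chelated tetrahedral intermediate prevents over-addition and enolisation, so the E-enone forms with C11′ intact.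

Step 15
Reactants: 29 (3E,6R,10E,12R,14E)-12-[(tert-butyldimethylsilyl)oxy]-2-hydroxy-16-(2-hydroxy-5-methoxy-3-methylphenyl)-2,6,10,14-tetramethylhexadeca-3,10,14-trien-5-one
Product: 30 (3E,6R,10E,12R,14E)-2,12-dihydroxy-16-(2-hydroxy-5-methoxy-3-methylphenyl)-2,6,10,14-tetramethylhexadeca-3,10,14-trien-5-one (CNP0214110.1)
Conditions: HF·pyridine, THF/pyridine, 0 → 20 °C
Reagents that add atoms: none
Why: Buffered fluoride desilylation of the allylic TBS ether is mild enough to leave the epimerisable α-methyl enone, the tertiary allylic alcohol and the prenyl-type phenol unchanged.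

**Compound list**
1 | 4-methoxy-2-methylphenol | COc1ccc(O)c(C)c1 | starting material
2 | sodium 4-methoxy-2-methylphenolate | COc1ccc([O-])c(C)c1.[Na+] | intermediate
3 | 2-(hydroxymethyl)-4-methoxy-6-methylphenol | COc1cc(C)c(O)c(CO)c1 | intermediate
4 | methyl (2R)-oxirane-2-carboxylate | COC(=O)[C@H]1CO1 | starting material
5 | ethynyltrimethylsilane | C#C[Si](C)(C)C | starting material
6 | lithium (trimethylsilyl)acetylide | [Li]C#C[Si](C)(C)C | intermediate
7 | methyl (2R)-2-hydroxy-5-(trimethylsilyl)pent-4-ynoate | COC(=O)[C@H](O)CC#C[Si](C)(C)C | intermediate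
8 | methyl (2R)-2-[(tert-butyldimethylsilyl)oxy]-5-(trimethylsilyl)pent-4-ynoate | COC(=O)[C@H](O[Si](C)(C)C(C)(C)C)CC#C[Si](C)(C)C | intermediate
9 | (2R)-2-[(tert-butyldimethylsilyl)oxy]-5-(trimethylsilyl)pent-4-ynal | O=C[C@H](O[Si](C)(C)C(C)(C)C)CC#C[Si](C)(C)C | intermediate
10 | tert-butyl{[(3R)-1,1-dibromo-6-(trimethylsilyl)hex-1-en-5-yn-3-yl]oxy}dimethylsilane | BrC(Br)=C[C@H](O[Si](C)(C)C(C)(C)C)CC#C[Si](C)(C)C | intermediate
11 | methyl (2R)-3-hydroxy-2-methylpropanoate | COC(=O)[C@H](C)CO | starting material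
12 | methyl (2S)-3-iodo-2-methylpropanoate | COC(=O)[C@H](C)CI | intermediate
13 | bromoethene | C=CBr | starting material
14 | iodo[(2S)-3-methoxy-2-methyl-3-oxopropyl]zinc | COC(=O)[C@H](C)C[Zn]I | intermediate
15 | methyl (2R)-2-methylpent-4-enoate | COC(=O)[C@H](C)CC=C | intermediate
16 | (2R)-N-methoxy-N,2-dimethylpent-4-enamide | CON(C)C(=O)[C@H](C)CC=C | intermediate
17 | (2R)-5-(9-borabicyclo[3.3.1]nonan-9-yl)-N-methoxy-N,2-dimethylpentanamide | CON(C)C(=O)[C@H](C)CCCB1C2CCCC1CCC2 | intermediate
18 | (2R,6Z,8R)-6-bromo-8-[(tert-butyldimethylsilyl)oxy]-N-methoxy-N,2-dimethyl-11-(trimethylsilyl)undec-6-en-10-ynamide | C[Si](C)(C)C#CC[C@@H](O[Si](C)(C)C(C)(C)C)/C=C(\Br)CCC[C@@H](C)C(=O)N(C)OC | intermediate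
19 | (2R,6E,8R)-8-[(tert-butyldimethylsilyl)oxy]-N-methoxy-N,2,6-trimethyl-11-(trimethylsilyl)undec-6-en-10-ynamide | C[Si](C)(C)C#CC[C@@H](O[Si](C)(C)C(C)(C)C)/C=C(\C)CCC[C@@H](C)C(=O)N(C)OC | intermediate
20 | (2R,6E,8R)-8-[(tert-butyldimethylsilyl)oxy]-N-methoxy-N,2,6-trimethylundec-6-en-10-ynamide | C#CC[C@@H](O[Si](C)(C)C(C)(C)C)/C=C(\C)CCC[C@@H](C)C(=O)N(C)OC | intermediate
21 | (2R,6E,8R,10E)-8-[(tert-butyldimethylsilyl)oxy]-N-methoxy-N,2,6,10-tetramethyl-11-(4,4,5,5-tetramethyl-1,3,2-dioxaborolan-2-yl)undeca-6,10-dienamide | CC1(C)OB(/C=C(\C)C[C@@H](O[Si](C)(C)C(C)(C)C)/C=C(\C)CCC[C@@H](C)C(=O)N(C)OC)OC1(C)C | intermediate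
22 | [(1E,4R,5E,10R)-4-[(tert-butyldimethylsilyl)oxy]-11-[methoxy(methyl)amino]-2,6,10-trimethyl-11-oxoundeca-1,5-dien-1-yl]boronic acid | OB(O)/C=C(\C)C[C@@H](O[Si](C)(C)C(C)(C)C)/C=C(\C)CCC[C@@H](C)C(=O)N(C)OC | intermediate
23 | 4-methoxy-2-methyl-6-methylidenecyclohexa-2,4-dien-1-one | COC1=CC(=C)C(=O)C(C)=C1 | intermediate
24 | (2R,6E,8R,10E)-8-[(tert-butyldimethylsilyl)oxy]-12-(2-hydroxy-5-methoxy-3-methylphenyl)-N-methoxy-N,2,6,10-tetramethyldodeca-6,10-dienamide | COc1cc(C)c(O)c(C/C=C(\C)C[C@@H](O[Si](C)(C)C(C)(C)C)/C=C(\C)CCC[C@@H](C)C(=O)N(C)OC)c1 | intermediate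
25 | 2-methylbut-3-yn-2-ol | CC(C)(O)C#C | starting material
26 | (3E)-2-methyl-4-(tributylstannyl)but-3-en-2-ol | CCCC[Sn](CCCC)(CCCC)/C=C/C(C)(C)O | intermediate
27 | lithium 2-[(2E,5R,6E,11R)-5-[(tert-butyldimethylsilyl)oxy]-12-[methoxy(methyl)amino]-3,7,11-trimethyl-12-oxododeca-2,6-dien-1-yl]-4-methoxy-6-methylphenolate | COc1cc(C)c(O[Li])c(C/C=C(\C)C[C@@H](O[Si](C)(C)C(C)(C)C)/C=C(\C)CCC[C@@H](C)C(=O)N(C)OC)c1 | intermediate
28 | lithium (3E)-4-lithio-2-methylbut-3-en-2-olate | [Li]/C=C/C(C)(C)O[Li] | intermediate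
29 | (3E,6R,10E,12R,14E)-12-[(tert-butyldimethylsilyl)oxy]-2-hydroxy-16-(2-hydroxy-5-methoxy-3-methylphenyl)-2,6,10,14-tetramethylhexadeca-3,10,14-trien-5-one | COc1cc(C)c(O)c(C/C=C(\C)C[C@@H](O[Si](C)(C)C(C)(C)C)/C=C(\C)CCC[C@@H](C)C(=O)/C=C/C(C)(C)O)c1 | intermediate
30 | (3E,6R,10E,12R,14E)-2,12-dihydroxy-16-(2-hydroxy-5-methoxy-3-methylphenyl)-2,6,10,14-tetramethylhexadeca-3,10,14-trien-5-one | COc1cc(C)c(O)c(C/C=C(\C)C[C@@H](O)/C=C(\C)CCC[C@@H](C)C(=O)/C=C/C(C)(C)O)c1 | target

**Step count and risks**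

Total step count: 15. Longest linear sequence: 10 steps (steps 2, 3, 4, 5, 9, 10, 11, 12, 14, 15, starting from 4).

Most likely to fail:

Step 12 (the proposed new photochemical alkenylation). Alkenyl transfer from boron may not compete with rehydration or oligomerisation of 23. The quinone methide may instead undergo hetero-Diels–Alder addition to the alkenylboron double bond. The product 24, a 2-allylphenol, may photocyclise to a chroman on over-irradiation. The fallback uses known chemistry, sets out from 3 and 22 and comes back at 24. Treating 3 with acetyl bromide (CH2Cl2, 0 °C) gives 2-(bromomethyl)-4-methoxy-6-methylphenyl acetate F1. Suzuki–Miyaura coupling of this benzylic bromide with 22 (PdCl2(dppf), K3PO4, THF/H2O, 50 °C) gives (2R,6E,8R,10E)-12-(2-acetoxy-5-methoxy-3-methylphenyl)-8-[(tert-butyldimethylsilyl)oxy]-N-methoxy-N,2,6,10-tetramethyldodeca-6,10-dienamide F2. Brief K2CO3/MeOH cleaves the aryl acetate and gives 24.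

Step 9 (trans-selective mono-coupling of the 1,1-dibromoalkene). Double alkylation, or erosion of the trans selectivity next to the bulky CH(OTBS) group, would give mixtures. The fallback sets out from 10 and comes back at 19. Treating 10 with n-BuLi (2 equiv, −78 °C) and then MeI completes the Corey–Fuchs sequence to tert-butyldimethyl{[(4R)-7-(trimethylsilyl)hepta-2,6-diyn-4-yl]oxy}silane F3. Hydrozirconation with Cp2Zr(H)Cl (1.1 equiv, 0 °C), which should take the methyl-capped alkyne in preference to the silyl-capped one and place zirconium on the methyl-bearing carbon, followed by I2, gives tert-butyl{[(2E,4R)-2-iodo-7-(trimethylsilyl)hept-2-en-6-yn-4-yl]oxy}dimethylsilane F4. B-alkyl Suzuki coupling of F4 with borane 17 (PdCl2(dppf), AsPh3, aq. K3PO4) gives 19 directly. The K2CO3/MeOH treatment of step 10 then leads on to 20.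

Step 11 (copper-catalysed methylboration). The regioselectivity of borylcupration on an alkyl-substituted terminal alkyne, competing alkyne deprotonation, or loss of material in the periodate stage could lower the yield. The fallback sets out from 20 and comes back at 21. Negishi methylalumination (AlMe3, Cp2ZrCl2 cat., 1 equiv H2O, CH2Cl2, −20 °C) followed by I2 gives (2R,6E,8R,10E)-8-[(tert-butyldimethylsilyl)oxy]-11-iodo-N-methoxy-N,2,6,10-tetramethylundeca-6,10-dienamide F5. Stereoretentive Miyaura borylation (B2pin2, PdCl2(dppf), KOPh, toluene, 50 °C) converts F5 into 21. The periodate treatment of step 11 then gives 22.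

Further compounds
F1 | step 12 | 2-(bromomethyl)-4-methoxy-6-methylphenyl acetate | COc1cc(C)c(OC(C)=O)c(CBr)c1
F2 | step 12 | (2R,6E,8R,10E)-12-(2-acetoxy-5-methoxy-3-methylphenyl)-8-[(tert-butyldimethylsilyl)oxy]-N-methoxy-N,2,6,10-tetramethyldodeca-6,10-dienamide | COc1cc(C)c(OC(C)=O)c(C/C=C(\C)C[C@@H](O[Si](C)(C)C(C)(C)C)/C=C(\C)CCC[C@@H](C)C(=O)N(C)OC)c1
F3 | step 9 | tert-butyldimethyl{[(4R)-7-(trimethylsilyl)hepta-2,6-diyn-4-yl]oxy}silane | CC#C[C@H](O[Si](C)(C)C(C)(C)C)CC#C[Si](C)(C)C
F4 | step 9 | tert-butyl{[(2E,4R)-2-iodo-7-(trimethylsilyl)hept-2-en-6-yn-4-yl]oxy}dimethylsilane | C/C(I)=C\[C@H](O[Si](C)(C)C(C)(C)C)CC#C[Si](C)(C)C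
F5 | step 11 | (2R,6E,8R,10E)-8-[(tert-butyldimethylsilyl)oxy]-11-iodo-N-methoxy-N,2,6,10-tetramethylundeca-6,10-dienamide | I/C=C(\C)C[C@@H](O[Si](C)(C)C(C)(C)C)/C=C(\C)CCC[C@@H](C)C(=O)N(C)OC
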